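## Retrosynthetic overview

1. The plan rests on the hexasubstituted benzene ring of the isochromanone: C4a, C5 with the CH2 bridge, C6–OH, C7–CH3, C8–OH, and C8a with the C1 carbonyl. Its 2,4-dihydroxybenzoate pattern is what a 1,1,3-trioxygenated diene and an alkynoate deliver, so the ring is assembled from open chains with all six substituents already in place.
2. In the end game the chromone 5-OH comes from its methyl ether (BCl3) and the δ-lactone (O2–C1) from a hydroxy ester. The key cut at C5–C4a and C8–C8a leads to two partners: a 1-methoxy-1,3-bis(silyloxy)penta-1,3-diene carrying the chromon-6-ylmethyl group on its terminus, and methyl (R)-5-silyloxyhex-2-ynoate, which brings C3.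
3. The diene comes from a δ-aryl-α-methyl-β-keto ester by two-stage silylation. The keto ester comes from 6-iodo-5,7-dimethoxy-2-methylchromone by Heck arylation of an allylic alcohol, and the iodide comes from eugenin.
4. Ring order: both chromone rings are bought with eugenin, then the benzene ring of the isochromanone is formed (step 9), then the lactone ring (step 10).

Key step: step 9

Remark: any base or silylating agent strong enough to enolise the ester also removes a proton from the vinylogously acidic chromone 2-CH3, so the diene is made with both sites silylated and the chromone passes through the key step as its 2-methylidene-4-silyloxy-2H-chromene form, which mild acid turns back into the chromone.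

## Route

Step 1
Reactants: 1 eugenin (5-hydroxy-7-methoxy-2-methyl-4H-chromen-4-one)
Product: 2 5-hydroxy-6-iodo-7-methoxy-2-methyl-4H-chromen-4-one
Conditions: BnMe3N·ICl2 (1.0 equiv), CaCO3, CH2Cl2–MeOH, rt
Reagents that add atoms: benzyltrimethylammonium dichloroiodate, C[N+](C)(C)Cc1ccccc1.Cl[I-]Cl
Why: Electrophilic aromatic iodination; with the 5-OH free and the medium buffered by CaCO3 the phenol directs iodine to its only open ortho position, C6, rather than to C8, as is known for 5-hydroxy-7-alkoxy-chromones and -flavones, and one equivalent of reagent should hold back a second iodination.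

Step 2
Reactants: 2 5-hydroxy-6-iodo-7-methoxy-2-methyl-4H-chromen-4-one
Product: 3 6-iodo-5,7-dimethoxy-2-methyl-4H-chromen-4-one
Conditions: MeI (3 equiv), K2CO3 (3 equiv), DMF, 45 °C
Reagents that add atoms: iodomethane, CI
Why: Williamson etherification; the chelated and iodine-flanked 5-OH needs warm DMF and excess MeI, K2CO3 is too weak to deprotonate the 2-methyl group, and a methyl ether peri to the C4 carbonyl is the one ether that can later be cleaved beside the 7-OMe group.

Step 3
Reactants: 4 methyl propanoate; 5 acrolein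
Product: 7 methyl 3-hydroxy-2-methylpent-4-enoate (racemic syn/anti mixture), via lithium enolate 6 (not isolated)
Conditions: LiN(i-Pr)2 (LDA, commercial solution, 1.05 equiv), THF, −78 °C; 5; AcOH quench
Reagents that add atoms: none
Why: Lithium-enolate aldol addition, which goes 1,2 on acrolein at low temperature; relative and absolute configuration are irrelevant because the carbinol carbon becomes a ketone in step 4 and the α-carbon becomes sp2 in step 5.

Step 4
Reactants: 3 6-iodo-5,7-dimethoxy-2-methyl-4H-chromen-4-one; 7 methyl 3-hydroxy-2-methylpent-4-enoate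
Product: 9 methyl 5-(5,7-dimethoxy-2-methyl-4-oxo-4H-chromen-6-yl)-2-methyl-3-oxopentanoate (racemic), via enol 8 (not isolated)
Conditions: 7 (1.5 equiv), Pd(OAc)2 (5 mol %), n-Bu4NCl (1 equiv), NaHCO3 (2.5 equiv), DMF, 70 °C
Reagents that add atoms: none
Why: Heck arylation of a secondary allylic alcohol under Jeffery conditions: the arylpalladium species adds to the terminal alkene carbon, β-hydride elimination takes the carbinol hydrogen and enol 8 tautomerises to the ketone, so the complete five-carbon chain is attached under NaHCO3 only, without a strong base that the acidic 2-methylchromone and its C2 acceptor site would not tolerate.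

Step 5
Reactants: 9 methyl 5-(5,7-dimethoxy-2-methyl-4-oxo-4H-chromen-6-yl)-2-methyl-3-oxopentanoate
Product: 10 methyl 5-(5,7-dimethoxy-2-methyl-4-oxo-4H-chromen-6-yl)-2-methyl-3-(trimethylsilyloxy)pent-2-enoate (E/Z mixture)
Conditions: Me3SiCl (1.6 equiv), Et3N (2 equiv), PhMe, rt, 48 h; filter, evaporate
Reagents that add atoms: chlorotrimethylsilane, C[Si](C)(C)Cl
Why: O-Silylation of the β-keto ester enol with an amine base, the usual first stage of a Chan-type diene synthesis and known for 2-alkyl acetoacetates; Me3SiCl is not electrophilic enough to activate the chromone carbonyl.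

Step 6
Reactants: 10 methyl 5-(5,7-dimethoxy-2-methyl-4-oxo-4H-chromen-6-yl)-2-methyl-3-(trimethylsilyloxy)pent-2-enoate
Product: 12 1-methoxy-2-methyl-1,3-bis(trimethylsilyloxy)-5-[5,7-dimethoxy-2-methylidene-4-(trimethylsilyloxy)-2H-chromen-6-yl]penta-1,3-diene, via dilithium bis-dienolate 11 (not isolated)
Conditions: 10 added slowly to LiN(i-Pr)2 (2.3 equiv), THF, −78 °C, 1 h; Me3SiCl (3 equiv), −78 → 0 °C; evaporate, dry hexane–PhMe, filter under Ar, use crude
Reagents that add atoms: chlorotrimethylsilane, C[Si](C)(C)Cl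
Why: Kinetic γ-deprotonation of the β-silyloxy enoate and O-silylation of the ester dienolate, the second stage of the Chan-type diene synthesis; slow addition of 10 to more than two equivalents of base deprotonates the chromone 2-CH3 as well, so that no site selectivity is asked for, the chromone is shielded as a silyl dienol ether, and the arylmethyl group is expected to lie mainly outward (3Z) as in other 4-alkyl dienes of this class.

Step 7
Reactants: 13 (R)-pent-4-yn-2-ol
Product: 14 (R)-tert-butyldimethyl(pent-4-yn-2-yloxy)silane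
Conditions: TBSCl (1.2 equiv), imidazole (2.2 equiv), CH2Cl2, rt
Reagents that add atoms: tert-butylchlorodimethylsilane, CC(C)(C)[Si](C)(C)Cl
Why: Imidazole-promoted silyl ether formation at oxygen, which leaves the C–O bond and thus the R configuration untouched and removes the proton that would destroy the ketene acetal in step 9.

Step 8
Reactants: 14 (R)-tert-butyldimethyl(pent-4-yn-2-yloxy)silane
Product: 16 methyl (R)-5-(tert-butyldimethylsilyloxy)hex-2-ynoate, via lithium acetylide 15 (not isolated)
Conditions: n-BuLi (1.05 equiv), THF, −78 °C; ClCO2Me (1.3 equiv), −78 → 0 °C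
Reagents that add atoms: methyl chloroformate, COC(=O)Cl
Why: Deprotonation of the terminal alkyne and C-acylation of the lithium acetylide with a chloroformate, a standard ynoate synthesis to which the silyl ether and the remote stereocentre are inert.

Step 9
Reactants: 12 1-methoxy-2-methyl-1,3-bis(trimethylsilyloxy)-5-[5,7-dimethoxy-2-methylidene-4-(trimethylsilyloxy)-2H-chromen-6-yl]penta-1,3-diene; 16 methyl (R)-5-(tert-butyldimethylsilyloxy)hex-2-ynoate
Product: 19 methyl 2,4-dihydroxy-3-methyl-5-[(5,7-dimethoxy-2-methyl-4-oxo-4H-chromen-6-yl)methyl]-6-[(2R)-2-(tert-butyldimethylsilyloxy)propyl]benzoate, via cyclohexa-1,4-diene cycloadduct 17 (not isolated), via tris-O-silylated arene 18 (not isolated)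
Conditions: 16 (3 equiv, excess recovered), N,O-bis(trimethylsilyl)acetamide (BSA, 2 equiv), PhMe (2 M), sealed tube, 130 °C; then 0.5 M aq. citric acid–THF, rt
Reagents that add atoms: none
Why: The donor-rich diene of 12 and the ester-polarised alkyne of 16 combine in a thermal normal-electron-demand Diels–Alder reaction, concerted but strongly asynchronous with the C5–C4a bond leading (at the limit a Mukaiyama–Michael addition followed by closure of C8–C8a), which is the established resorcylate synthesis from 1-alkoxy-1,3-bis(silyloxy)dienes and alkynoates, β-alkyl ynoates included when heated. The benzene ring is closed by this intermolecular [4+2] cycloaddition, and cyclohexa-1,4-diene 17 aromatises to 18 by 1,4-elimination of methanol from the ketal carbon C8 and the doubly allylic C5–H. The selectivity needed is regiochemical: the largest HOMO coefficient sits on the diene terminus remote from the ketene acetal (future C5) and the largest LUMO coefficient on the ynoate β-carbon (future C4a), so the ester ends up beside the C8 oxygen and the silyloxypropyl chain beside the methylene bridge. No lasting stereocentre is made, since C5 and C8 of 17 become sp2, and C3 is only carried along, two saturated bonds away from the reacting alkyne. Lewis acids are left out because they would turn a chromone into a benzopyrylium acceptor for the diene, the masked chromone of 12 is an s-trans dienol ether that cannot cycloadd, and BSA silylates the liberated methanol before it can protonate unreacted ketene acetal. If part of 17 loses silanol instead of methanol, the 8-O-methyl ether so formed lies ortho to the C1 carbonyl and is cleaved with the chromone 5-O-methyl group in step 11.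

Step 10
Reactants: 19 methyl 2,4-dihydroxy-3-methyl-5-[(5,7-dimethoxy-2-methyl-4-oxo-4H-chromen-6-yl)methyl]-6-[(2R)-2-(tert-butyldimethylsilyloxy)propyl]benzoate
Product: 21 (3R)-6,8-dihydroxy-5-[(5,7-dimethoxy-2-methyl-4-oxo-4H-chromen-6-yl)methyl]-3,7-dimethylisochroman-1-one, via hydroxy ester 20 (not isolated)
Conditions: p-TsOH·H2O (0.3 equiv), MeOH, 40 °C; evaporate; PhMe, 80 °C
Reagents that add atoms: none
Why: Acid-catalysed methanolysis of the secondary silyl ether followed by intramolecular transesterification (6-exo-trig attack of the C3 hydroxyl on the ester carbonyl) closes the δ-lactone; only the acyl–oxygen bond of the ester is broken, so C3 stays R, and the catalytic sulfonic acid is mild enough for the electron-rich diarylmethane.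

Step 11
Reactants: 21 (3R)-6,8-dihydroxy-5-[(5,7-dimethoxy-2-methyl-4-oxo-4H-chromen-6-yl)methyl]-3,7-dimethylisochroman-1-one
Product: 22 (3R)-6,8-dihydroxy-5-[(5-hydroxy-7-methoxy-2-methyl-4-oxo-4H-chromen-6-yl)methyl]-3,7-dimethylisochroman-1-one (CNP0180307.1)
Conditions: BCl3 (5 equiv, 1 M in CH2Cl2), CH2Cl2, −78 → 0 °C; then H2O
Reagents that add atoms: none
Why: Chelation-controlled aryl methyl ether cleavage: boron binds the chromone C4 carbonyl and the peri 5-OMe oxygen in a six-membered chelate and chloride removes that methyl group, whereas the 7-OMe group has no neighbouring carbonyl and the lactone and phenols only form borates that water hydrolyses.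

## Compound list

1 | eugenin (5-hydroxy-7-methoxy-2-methyl-4H-chromen-4-one) | COc1cc(O)c2c(c1)oc(C)cc2=O | starting material
2 | 5-hydroxy-6-iodo-7-methoxy-2-methyl-4H-chromen-4-one | COc1cc2oc(C)cc(=O)c2c(O)c1I | intermediate
3 | 6-iodo-5,7-dimethoxy-2-methyl-4H-chromen-4-one | COc1cc2oc(C)cc(=O)c2c(OC)c1I | intermediate
4 | methyl propanoate | CCC(=O)OC | starting material
5 | acrolein | C=CC=O | starting material
6 | lithium enolate of methyl propanoate (not isolated) | CC=C(OC)O[Li] | intermediate
7 | methyl 3-hydroxy-2-methylpent-4-enoate (racemic syn/anti mixture) | COC(=O)C(C)C(O)C=C | intermediate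
8 | methyl 5-(5,7-dimethoxy-2-methyl-4-oxo-4H-chromen-6-yl)-3-hydroxy-2-methylpent-3-enoate (enol, not isolated) | COC(=O)C(C)C(O)=CCc1c(OC)cc2oc(C)cc(=O)c2c1OC | intermediate
9 | methyl 5-(5,7-dimethoxy-2-methyl-4-oxo-4H-chromen-6-yl)-2-methyl-3-oxopentanoate (racemic) | COC(=O)C(C)C(=O)CCc1c(OC)cc2oc(C)cc(=O)c2c1OC | intermediate
10 | methyl 5-(5,7-dimethoxy-2-methyl-4-oxo-4H-chromen-6-yl)-2-methyl-3-(trimethylsilyloxy)pent-2-enoate (E/Z mixture) | COC(=O)C(C)=C(CCc1c(OC)cc2oc(C)cc(=O)c2c1OC)O[Si](C)(C)C | intermediate
11 | dilithium bis-dienolate of 10 (not isolated) | COC(O[Li])=C(C)C(O[Si](C)(C)C)=CCc1c(OC)cc2OC(=C)C=C(O[Li])c2c1OC | intermediate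
12 | 1-methoxy-2-methyl-1,3-bis(trimethylsilyloxy)-5-[5,7-dimethoxy-2-methylidene-4-(trimethylsilyloxy)-2H-chromen-6-yl]penta-1,3-diene | COC(O[Si](C)(C)C)=C(C)C(O[Si](C)(C)C)=CCc1c(OC)cc2OC(=C)C=C(O[Si](C)(C)C)c2c1OC | intermediate
13 | (R)-pent-4-yn-2-ol | C#CC[C@@H](C)O | starting material
14 | (R)-tert-butyldimethyl(pent-4-yn-2-yloxy)silane | C#CC[C@@H](C)O[Si](C)(C)C(C)(C)C | intermediate
15 | lithium acetylide of 14 (not isolated) | [Li]C#CC[C@@H](C)O[Si](C)(C)C(C)(C)C | intermediate
16 | methyl (R)-5-(tert-butyldimethylsilyloxy)hex-2-ynoate | COC(=O)C#CC[C@@H](C)O[Si](C)(C)C(C)(C)C | intermediate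
17 | cyclohexa-1,4-diene cycloadduct of 12 and 16 (mixture at the two transient ring centres, not isolated) | COC(=O)C1=C(C[C@@H](C)O[Si](C)(C)C(C)(C)C)C(Cc2c(OC)cc3OC(=C)C=C(O[Si](C)(C)C)c3c2OC)C(O[Si](C)(C)C)=C(C)C1(OC)O[Si](C)(C)C | intermediate
18 | tris-O-silylated arene (2,4-bis(trimethylsilyl) ether of 19 with the chromone still masked, not isolated) | COC(=O)c1c(C[C@@H](C)O[Si](C)(C)C(C)(C)C)c(Cc2c(OC)cc3OC(=C)C=C(O[Si](C)(C)C)c3c2OC)c(O[Si](C)(C)C)c(C)c1O[Si](C)(C)C | intermediate
19 | methyl 2,4-dihydroxy-3-methyl-5-[(5,7-dimethoxy-2-methyl-4-oxo-4H-chromen-6-yl)methyl]-6-[(2R)-2-(tert-butyldimethylsilyloxy)propyl]benzoate | COc1cc2oc(C)cc(=O)c2c(OC)c1Cc1c(O)c(C)c(O)c(C(=O)OC)c1C[C@@H](C)O[Si](C)(C)C(C)(C)C | intermediate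
20 | methyl 2,4-dihydroxy-3-methyl-5-[(5,7-dimethoxy-2-methyl-4-oxo-4H-chromen-6-yl)methyl]-6-[(2R)-2-hydroxypropyl]benzoate (not isolated) | COc1cc2oc(C)cc(=O)c2c(OC)c1Cc1c(O)c(C)c(O)c(C(=O)OC)c1C[C@@H](C)O | intermediate
21 | (3R)-6,8-dihydroxy-5-[(5,7-dimethoxy-2-methyl-4-oxo-4H-chromen-6-yl)methyl]-3,7-dimethylisochroman-1-one | COc1cc2oc(C)cc(=O)c2c(OC)c1Cc1c(O)c(C)c(O)c2c1C[C@@H](C)OC2=O | intermediate
22 | (3R)-6,8-dihydroxy-5-[(5-hydroxy-7-methoxy-2-methyl-4-oxo-4H-chromen-6-yl)methyl]-3,7-dimethylisochroman-1-one | COc1cc2oc(C)cc(=O)c2c(O)c1Cc1c(O)c(C)c(O)c2c1C[C@@H](C)OC2=O | target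

## Step count and risks

Total steps: 11. Longest linear sequence: 8 (steps 1, 2, 4, 5, 6, 9, 10, 11).

**Step 9.**
- *Risk:* The cycloaddition of a pentasubstituted diene with a β-alkyl ynoate may be so slow that thermal protodesilylation and silyl migration of the ketene acetal outrun C–C bond formation.
- *Fallback:* It sets out from 14 and 12 and comes back at 19, and it changes the activating group of the dienophile and the way the carboxyl oxidation level is reached.
- Alkyne 14 is lithiated with n-BuLi and formylated with DMF to (R)-5-(tert-butyldimethylsilyloxy)hex-2-ynal F1. Its aldehyde lowers the alkyne LUMO much more than an ester does, so it should add to 12 near room temperature with the same polarity-controlled orientation.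
- Citric acid work-up should give 2,4-dihydroxy-3-methyl-5-[(5,7-dimethoxy-2-methyl-4-oxo-4H-chromen-6-yl)methyl]-6-[(2R)-2-(tert-butyldimethylsilyloxy)propyl]benzaldehyde F2.
- Pinnick oxidation (NaClO2, NaH2PO4, 2-methylbut-2-ene, t-BuOH–H2O) leads to the corresponding benzoic acid F3.
- One equivalent of Me3SiCHN2 in PhMe–MeOH esterifies the carboxyl group to give 19.

**Step 6.**
- *Risk:* Metalation may be incomplete or misdirected (ring lithiation at chromone C3, or silylation at carbon instead of oxygen of the chromone anion), and the ketene acetal may hydrolyse during handling.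
- *Fallback:* It sets out from 16 and 3 and comes back at 21. It takes the chromone out of every enolisation and forms the methylene bridge after the arene.
- Commercial methyl 2-methyl-3-oxobutanoate is silylated (Me3SiCl, Et3N) to methyl 2-methyl-3-(trimethylsilyloxy)but-2-enoate F4. Treatment with LiN(i-Pr)2 and Me3SiCl then gives 1-methoxy-2-methyl-1,3-bis(trimethylsilyloxy)buta-1,3-diene F5.
- F5, used in excess, reacts with 16 in PhMe at 110 °C. After citric acid work-up this should give methyl 2,4-dihydroxy-3-methyl-6-[(2R)-2-(tert-butyldimethylsilyloxy)propyl]benzoate F6.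
- The acid conditions of step 10 convert F6 into (3R)-6,8-dihydroxy-3,7-dimethylisochroman-1-one F7. Its C5 is the only unsubstituted ring carbon and lies ortho to 6-OH and para to 8-OH.
- Stille coupling of 3 with Bu3SnCH2OH (Pd(PPh3)4, dioxane, 100 °C) gives 6-(hydroxymethyl)-5,7-dimethoxy-2-methyl-4H-chromen-4-one F8.
- Friedel–Crafts benzylation of F7 by F8 (Sc(OTf)3 catalyst, MeNO2, rt) gives 21.

**Step 4.**
- *Risk:* Alkene insertion at the doubly ortho-substituted, electron-rich aryl iodide may be slow. Reductive loss of iodine and β-hydride elimination toward the benzylic side would then compete.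
- *Fallback:* It sets out from 3 and comes back at 9. It replaces the Heck/redox isomerisation by an sp2–sp3 cross-coupling and a malonate acylation.
- Negishi coupling of 3 with BrZnCH2CH2CO2Et (Pd(OAc)2, SPhos, THF, 50 °C) gives ethyl 3-(5,7-dimethoxy-2-methyl-4-oxo-4H-chromen-6-yl)propanoate F9.
- LiOH in THF–H2O at rt gives 3-(5,7-dimethoxy-2-methyl-4-oxo-4H-chromen-6-yl)propanoic acid F10.
- 1,1'-Carbonyldiimidazole gives the acyl imidazole F11.
- F11 acylates the magnesium enolate made from KO2CCH(CH3)CO2CH3, MgCl2 and Et3N (Masamune–Brooks homologation). Decarboxylation then gives 9.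

## Further compounds

F1 | step 9 | (R)-5-(tert-butyldimethylsilyloxy)hex-2-ynal | O=CC#CC[C@@H](C)O[Si](C)(C)C(C)(C)C
F2 | step 9 | 2,4-dihydroxy-3-methyl-5-[(5,7-dimethoxy-2-methyl-4-oxo-4H-chromen-6-yl)methyl]-6-[(2R)-2-(tert-butyldimethylsilyloxy)propyl]benzaldehyde | COc1cc2oc(C)cc(=O)c2c(OC)c1Cc1c(O)c(C)c(O)c(C=O)c1C[C@@H](C)O[Si](C)(C)C(C)(C)C
F3 | step 9 | 2,4-dihydroxy-3-methyl-5-[(5,7-dimethoxy-2-methyl-4-oxo-4H-chromen-6-yl)methyl]-6-[(2R)-2-(tert-butyldimethylsilyloxy)propyl]benzoic acid | COc1cc2oc(C)cc(=O)c2c(OC)c1Cc1c(O)c(C)c(O)c(C(=O)O)c1C[C@@H](C)O[Si](C)(C)C(C)(C)C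
F4 | step 6 | methyl 2-methyl-3-(trimethylsilyloxy)but-2-enoate | COC(=O)C(C)=C(C)O[Si](C)(C)C
F5 | step 6 | 1-methoxy-2-methyl-1,3-bis(trimethylsilyloxy)buta-1,3-diene | COC(O[Si](C)(C)C)=C(C)C(=C)O[Si](C)(C)C
F6 | step 6 | methyl 2,4-dihydroxy-3-methyl-6-[(2R)-2-(tert-butyldimethylsilyloxy)propyl]benzoate | COC(=O)c1c(O)c(C)c(O)cc1C[C@@H](C)O[Si](C)(C)C(C)(C)C
F7 | step 6 | (3R)-6,8-dihydroxy-3,7-dimethylisochroman-1-one | Cc1c(O)cc2C[C@@H](C)OC(=O)c2c1O
F8 | step 6 | 6-(hydroxymethyl)-5,7-dimethoxy-2-methyl-4H-chromen-4-one | COc1cc2oc(C)cc(=O)c2c(OC)c1CO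
F9 | step 4 | ethyl 3-(5,7-dimethoxy-2-methyl-4-oxo-4H-chromen-6-yl)propanoate | CCOC(=O)CCc1c(OC)cc2oc(C)cc(=O)c2c1OC
F10 | step 4 | 3-(5,7-dimethoxy-2-methyl-4-oxo-4H-chromen-6-yl)propanoic acid | OC(=O)CCc1c(OC)cc2oc(C)cc(=O)c2c1OC
F11 | step 4 | 6-[3-(1H-imidazol-1-yl)-3-oxopropyl]-5,7-dimethoxy-2-methyl-4H-chromen-4-one | O=C(CCc1c(OC)cc2oc(C)cc(=O)c2c1OC)n1ccnc1
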